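All runs stem from a simulated flask with constants of no real substance.

At 120 h the oak run still holds 41.0% of its substrate, and this flask is oak, so the question is what that leftover can still become.

| setting | oak | maple | flask |
|---|---|---|---|
| substrate | 0.050 M | 0.075 M | 0.050 M |
| reagent | 0.030 M | 0.030 M | 0.0300 M |
| remark | the very flask that is asked about, followed so far | run made earlier |  |
| time |  |  | 8.0 d |

| run | time / h | target / % | substrate / % |
|---|---|---|---|
| oak | 10.0 | 27.0 | 72.9 |
| oak | 15.0 | 33.5 | 65.7 |
| oak | 25.0 | 42.3 | 56.8 |
| oak | 40.0 | 49.8 | 49.7 |
| oak | 72.0 | 55.4 | 43.0 |
| oak | 120 | 58.0 | 41.0 |
| maple | 1.00 | 3.8 | 95.6 |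
| maple | 3.00 | 10.2 | 89.2 |
| maple | 6.00 | 17.7 | 82.2 |
| maple | 8.00 | 20.2 | 78.5 |
| maple | 12.0 | 25.6 | 73.4 |
| maple | 15.0 | 28.3 | 70.8 |

(each reading ± 0.3 percentage points)

- north-east: change nothing and wait 15 d more
- north-west: at 8.0 d add reagent, 50.0% of the amount charged, then wait 15 d
- north: at 8.0 d add substrate, 50.0% of the amount charged, then wait 15 d

- what is said of target includes crystals
- crystals is a solid; its amount is given per volume of the solution
- additions leave the volume as it is
- candidate steps: substrate + reagent -> isomer of the product; substrate + reagent -> target; crystals <-> target

- target, in percent of the substrate first charged, at 8.0 d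
- what to do for the largest gain in target; "none" if nothing gains more than 2 percentage points (north-east / north-west / north / none)
- target present, in percent of the substrate first charged, after north-east
- target present, in percent of the substrate first charged, after north-west

I follow oak in slow motion and count everything as a fraction of the substrate charge, on which scale reagent starts at 0.600. In the first instants substrate and reagent go one for one, mostly to target and a little to the isomer of the product, and crystals count as target. At the last oak reading, target is 98.3% of the substrate consumed. So I carry the reagent ceiling: the reagent charge as a fraction of the substrate charge, times that share, which is the target the reagent pays for when it is used up, 59.0%.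

The pace, meaning rate over the product of the two fractions, reads 0.0712 h⁻¹ from the first oak reading. The last maple reading, scaled to the oak substrate charge, gives 0.0714 h⁻¹, so these two readings agree on the product form.

In the middle, at 40.0 h, substrate reads 49.7% but reagent only 0.0970, so reagent, the limiting reagent, now holds the rate down. At the end, my integrated rate leaves 0.00102 of reagent at 8.0 d, so I expect 58.9% target. Waiting or adding substrate leaves the ceiling where it is, and the reagent still unused is worth 0.1 percentage points of target, which is less than the margin of 2 points.

North-west adds 0.300 of reagent to 0.400 of substrate and raises the ceiling to 88.5%. The substrate excess shrinks to 0.100, a quarter of what oak had. After 15 d, my integrated rate leaves 0.00613 of reagent unused, so I expect 87.9% target. I choose north-west.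

The forecast gives 58.7%, 58.8%, north-west and 87.6%, the last lower than my figure, and says: “Oak stalls near 59–60% conversion because the reagent (0.6 equivalents) runs out, not because of an equilibrium.”

The flask gives 58.6% at 8.0 d, 58.7% after north-east and 87.4% after north-west, a gain of 29 points.

    substrate + reagent → isomer of the product (k = 8.70 × 10⁻⁶ M⁻¹ s⁻¹)
    substrate + reagent → target (k = 3.90 × 10⁻⁴ M⁻¹ s⁻¹)
    crystals ⇌ target, rate k3*(cs3 - [target]) while solid is left; crystals form when [target] > cs3 (solubility = 37.0 mM, k = 0.00340 s⁻¹)

At 192 h the flask has 0.162% of its reagent charge free beside 40.1% of its substrate. After north-west it stands 1 point under the raised ceiling of 88.5%. A neighbour flask with 0.150 equiv of reagent has a ceiling of 14.7% and reads 14.7% target at 192 h.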